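The earlier runs and the new flask come from a simulation for an exercise; scatter was added.

Start from the reading time: each of the four flasks is read at 6.0 min, so ask how many Z half-times that span holds.

the same everywhere: Z 0.50 M
- north: J 0.45 M; X 0.28 M; temperature 30 °C; run made earlier
- south: J 0.45 M; X 1.1 M; temperature 52 °C; run made earlier
- birch: J 0.450 M; X 0.550 M; at 20 °C until 80 s, from then on at 60 °C; time 6.0 min
- cedar: J 0.450 M; X 0.550 M; temperature 60 °C; time 6.0 min
- elm: J 0.450 M; X 0.550 M; temperature 40 °C; time 6.0 min
- alder: J 0.450 M; X 0.550 M; temperature 20 °C; time 6.0 min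

| run | time / min | Q / % | Z / % |
|---|---|---|---|
| north | 4.00 | 9.8 | 12.5 |
| north | 8.00 | 1.8 | 5.2 |
| north | 12.0 | 0 | 3.3 |
| north | 20.0 | 0.6 | 0.9 |
| south | 1.00 | 0 | 0.3 |
| south | 2.00 | 0.4 | 0 |
| south | 3.00 | 0 | 0 |
| south | 4.00 | 0 | 0.8 |
| south | 5.00 | 0 | 0 |

(scatter of a reading: 0.5 percentage points)

- which flask leads in amount of Q, in percent of the Z charged ("all alike" within 1.5 percentage points) (birch / cedar / elm / alder / all alike)
- how much Q is there at the end, in percent of the Z charged: birch
- how much Q is there at the end, in percent of the Z charged: cedar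
- how much Q is there at the end, in percent of the Z charged: elm
- how much Q is there at the end, in percent of the Z charged: alder



Work with the fraction of Z left, f, and not with the Q made. Suppose a second-order fall, f = h/(h + t). The north run has 12.5 % of its Z left at 4.00 min, so h = t·f/(1 − f) gives 0.571 min. Call h the Z half-time, the time by which half of the Z charged is gone in such a fall.

But north stood at 30 °C, and the south run, with Z down to 0.3 % at 1.00 min, differs from it in both temperature and X, so it gives no figure for the heat effect. So guess a factor 2 in rate per 10 degrees, and set aside the different X. This reckoning is mine.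

Alder then has h = 1.14 min, so its reading holds 5.26 half-times and f = 16.0 %. Cedar has h = 0.0714 min and f = 1.18 %, so alder keeps more Z than cedar. Birch spends 4.67 min of its time at 60 °C, so count it with cedar.

Now treat Q the same way, as a fraction surviving. Its fall between the north readings reads 0.424 min⁻¹, with their scatter. Let Q be born at h. North then gives a share of 47.9 % of the Z gone, and alder, with the decay divided by 2, gives Q of about 14.4 %.

The forecast names alder as the leader, with alder at 10 % (5 % to 18 %), elm 1 %, birch 0.1 % and cedar 0 %, holding that “hot flasks should have destroyed Q”. My alder figure is higher than its figure.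

The flasks give alder in the lead: alder 24.2 %, elm 0.0965 %, birch 0 %, cedar 0 %.

    Z + J → Q (k = 0.0190 L mol⁻¹ s⁻¹, Ea = 67.0 kJ mol⁻¹)
    Z + X → E (k = 0.00240 L mol⁻¹ s⁻¹, Ea = 73.0 kJ mol⁻¹)
    2 X → G (k = 7.40 × 10⁻⁴ L mol⁻¹ s⁻¹, Ea = 51.0 kJ mol⁻¹)
    Q → D (k = 0.00410 s⁻¹, Ea = 82.0 kJ mol⁻¹)
    (constants at 20 °C)

Alder's Q stands above both estimates, and its Z left, 17.2 %, gives h = 1.24 min, against my 1.14 min; from it comes k = 1/(h·cZ), the rate constant of such a fall. Take a neighbour of alder charged with 0.20 M of Z, the rest unchanged, so that J stands at 2.25 equiv to Z. With unequal charges, f = (cJ − cZ)/(cJ·exp(k·t·(cJ − cZ)) − cZ), which gives 5.17 %. That flask ends with 6.83 % of its Z left and 28.9 % as Q.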